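**Retrosynthetic overview**
- The target is reached by one global O‑debenzylation of a tris(benzyl ether) diarylheptanone.
- Key disconnection: the aryl–C1 bond. C1 is the β‑carbon of the C3 ketone and is used as a nucleophile (ketone homoenolate, masked as a 1‑substituted cyclopropanol) against an electrophilic syringyl bromide in a Pd‑catalysed ring‑opening cross‑coupling.
- The cyclopropanol comes from an ethyl 5‑arylpentanoate by Kulinkovich cyclopropanation; the ester comes from an sp3–sp2 Negishi coupling.
- Both benzene rings are bought. The only ring formed is the cyclopropane (step 2), which is opened again in the key step (step 4).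

Assumption: the target SMILES has no stereocentre and no stereogenic double bond, so the compound is achiral and no stereocontrol is needed. Compounds 1 (sold as a 0.5 M solution in THF), 2 and 5 are taken as commercial; catalogue availability was not checked.

**Step 1**
Reactants: 1 (5‑ethoxy‑5‑oxopentyl)zinc bromide; 2 1,2‑bis(benzyloxy)‑4‑bromobenzene
Product: 3 ethyl 5‑[3,4‑bis(benzyloxy)phenyl]pentanoate
Conditions: 1 (1.3 equiv), Pd(OAc)2 (2 mol %), SPhos (4 mol %), THF, rt to 40 °C
Reagents that add atoms: none
Why: Negishi cross‑coupling, in which a primary alkylzinc halide carrying an ester couples with an aryl bromide because the bulky biaryl phosphine makes reductive elimination faster than β‑hydride elimination, while the ester and benzyl ethers are inert to the organozinc; no stereocentre is formed.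

**Step 2**
Reactants: 3 ethyl 5‑[3,4‑bis(benzyloxy)phenyl]pentanoate
Product: 4 1‑{4‑[3,4‑bis(benzyloxy)phenyl]butyl}cyclopropan‑1‑ol
Conditions: EtMgBr (3 equiv, slow addition), Ti(OiPr)4 (0.3 equiv), THF, 0 °C to rt; then aq. NH4Cl
Reagents that add atoms: ethylmagnesium bromide, CC[Mg]Br
Why: Kulinkovich cyclopropanation, in which EtMgBr and Ti(OiPr)4 form a titanacyclopropane that acts as a 1,2‑dicarbanion and adds twice to the ester carbonyl to close the 1‑substituted cyclopropanol, leaving the aryl benzyl ethers untouched; the carbinol carbon carries two identical CH2 arms, so no stereocentre arises.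

**Step 3**
Reactants: 5 4‑bromo‑2,6‑dimethoxyphenol
Product: 6 2‑(benzyloxy)‑5‑bromo‑1,3‑dimethoxybenzene
Conditions: BnBr (1.2 equiv), K2CO3 (2 equiv), DMF, 60 °C
Reagents that add atoms: benzyl bromide, BrCc1ccccc1
Why: Williamson ether synthesis, which masks the acidic phenol so that it cannot interfere with the palladium alkoxide in step 4 and uses the same benzyl group as the catechol so that one final hydrogenolysis frees all three phenols; no stereocentre is formed.

**Step 4 (key step)**
Reactants: 4 1‑{4‑[3,4‑bis(benzyloxy)phenyl]butyl}cyclopropan‑1‑ol; 6 2‑(benzyloxy)‑5‑bromo‑1,3‑dimethoxybenzene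
Product: 7 1‑[4‑(benzyloxy)‑3,5‑dimethoxyphenyl]‑7‑[3,4‑bis(benzyloxy)phenyl]heptan‑3‑one
Conditions: 4 (1.2 equiv), Pd(OAc)2 (5 mol %), XPhos (10 mol %), Cs2CO3 (2 equiv), toluene, 80 °C
Reagents that add atoms: none
Why: Palladium‑catalysed ring‑opening cross‑coupling of a cyclopropanol as a ketone homoenolate equivalent, in which 6 adds oxidatively to zerovalent palladium, the cesium cyclopropoxide of 4 replaces bromide on divalent palladium, strain‑driven β‑carbon elimination gives the β‑keto alkylpalladium (palladium homoenolate), and the bulky biaryl phosphine makes C(sp2)–C(sp3) reductive elimination faster than β‑hydride elimination, so the normally electrophilic β‑carbon of the ketone is joined as a nucleophile to the electrophilic aryl bromide; no stereocentre is formed.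

**Step 5**
Reactants: 7 1‑[4‑(benzyloxy)‑3,5‑dimethoxyphenyl]‑7‑[3,4‑bis(benzyloxy)phenyl]heptan‑3‑one
Product: 8 7‑(3,4‑dihydroxyphenyl)‑1‑(4‑hydroxy‑3,5‑dimethoxyphenyl)heptan‑3‑one (target)
Conditions: H2 (1 atm), Pd/C (10 wt % Pd), EtOAc/MeOH, rt; filtration and concentration under argon
Reagents that add atoms: none
Why: Catalytic hydrogenolysis of aryl benzyl ethers, which cleaves the three O–CH2Ph bonds while the aryl methyl ethers, the arene rings and the non‑benzylic dialkyl ketone are inert under these neutral conditions; the product has no stereocentre and is obtained as the single achiral compound.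

**Compound list**
1 | (5‑ethoxy‑5‑oxopentyl)zinc bromide | CCOC(=O)CCCC[Zn]Br | starting material
2 | 1,2‑bis(benzyloxy)‑4‑bromobenzene | Brc1ccc(OCc2ccccc2)c(OCc2ccccc2)c1 | starting material
3 | ethyl 5‑[3,4‑bis(benzyloxy)phenyl]pentanoate | CCOC(=O)CCCCc1ccc(OCc2ccccc2)c(OCc2ccccc2)c1 | intermediate
4 | 1‑{4‑[3,4‑bis(benzyloxy)phenyl]butyl}cyclopropan‑1‑ol | OC1(CCCCc2ccc(OCc3ccccc3)c(OCc3ccccc3)c2)CC1 | intermediate
5 | 4‑bromo‑2,6‑dimethoxyphenol | COc1cc(Br)cc(OC)c1O | starting material
6 | 2‑(benzyloxy)‑5‑bromo‑1,3‑dimethoxybenzene | COc1cc(Br)cc(OC)c1OCc1ccccc1 | intermediate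
7 | 1‑[4‑(benzyloxy)‑3,5‑dimethoxyphenyl]‑7‑[3,4‑bis(benzyloxy)phenyl]heptan‑3‑one | COc1cc(CCC(=O)CCCCc2ccc(OCc3ccccc3)c(OCc3ccccc3)c2)cc(OC)c1OCc1ccccc1 | intermediate
8 | 7‑(3,4‑dihydroxyphenyl)‑1‑(4‑hydroxy‑3,5‑dimethoxyphenyl)heptan‑3‑one | COc1cc(CCC(=O)CCCCc2ccc(O)c(O)c2)cc(OC)c1O | target

**Step count**
Total steps: 5. Longest linear sequence: 4 steps (1, 2, 4, 5); step 3 is a one‑step side branch.

**Three steps most likely to fail, with fallbacks**

Step 4 (homoenolate arylation). The palladium homoenolate may undergo β‑hydride elimination to an enone, or be protonated to the ethyl ketone, instead of reductive elimination. The fallback sets out from cyclopropanol 4 and turns the β‑hydride pathway into the productive one. Compound 4 is ring‑opened oxidatively (Pd(OAc)2 10 mol %, pyridine, O2 1 atm, toluene, 80 °C) to the vinyl ketone 7‑[3,4‑bis(benzyloxy)phenyl]hept‑1‑en‑3‑one F1. A Heck reaction of F1 with aryl bromide 6 (Pd(OAc)2, P(o‑tol)3, Et3N, DMF, 100 °C) gives (E)‑1‑[4‑(benzyloxy)‑3,5‑dimethoxyphenyl]‑7‑[3,4‑bis(benzyloxy)phenyl]hept‑1‑en‑3‑one F2. Submitting F2 to the step 5 conditions (H2, Pd/C) saturates the enone C=C and removes the three benzyl groups, so the fallback comes back to the route at target 8.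

Step 1 (alkyl Negishi coupling). The organozinc solution may have degraded, or the coupling may stall on the electron‑rich bromide. The fallback sets out from aryl bromide 2 and builds the chain through an sp–sp2 bond. Sonogashira coupling of 2 with commercial ethyl pent‑4‑ynoate (PdCl2(PPh3)2, CuI, Et3N, 70 °C) gives ethyl 5‑[3,4‑bis(benzyloxy)phenyl]pent‑4‑ynoate F3. The alkyne is then saturated with a homogeneous catalyst that does not cleave benzyl ethers (H2 3 atm, RhCl(PPh3)3 5 mol %, benzene/EtOH, 40 °C), and the fallback comes back to the route at ester 3.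

Step 2 (Kulinkovich cyclopropanation). Double ethyl addition to a tertiary alcohol or low conversion may lower the yield. The fallback sets out from ester 3 and closes the three‑membered ring by a 1,3‑reductive cyclisation instead of through a titanacyclopropane. Double chloromethylation of 3 (ICH2Cl, MeLi·LiBr, THF, −78 °C) gives 6‑[3,4‑bis(benzyloxy)phenyl]‑1‑chloro‑2‑(chloromethyl)hexan‑2‑ol F4. DePuy‑type ring closure of F4 (EtMgBr excess, FeCl3 5 mol %, Et2O, rt) gives the cyclopropanol, and the fallback comes back to the route at compound 4.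

**Further compounds**
F1 | step 4 | 7‑[3,4‑bis(benzyloxy)phenyl]hept‑1‑en‑3‑one | C=CC(=O)CCCCc1ccc(OCc2ccccc2)c(OCc2ccccc2)c1
F2 | step 4 | (E)‑1‑[4‑(benzyloxy)‑3,5‑dimethoxyphenyl]‑7‑[3,4‑bis(benzyloxy)phenyl]hept‑1‑en‑3‑one | COc1cc(/C=C/C(=O)CCCCc2ccc(OCc3ccccc3)c(OCc3ccccc3)c2)cc(OC)c1OCc1ccccc1
F3 | step 1 | ethyl 5‑[3,4‑bis(benzyloxy)phenyl]pent‑4‑ynoate | CCOC(=O)CCC#Cc1ccc(OCc2ccccc2)c(OCc2ccccc2)c1
F4 | step 2 | 6‑[3,4‑bis(benzyloxy)phenyl]‑1‑chloro‑2‑(chloromethyl)hexan‑2‑ol | OC(CCl)(CCl)CCCCc1ccc(OCc2ccccc2)c(OCc2ccccc2)c1
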